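Per day is the unit in which this flask is best reckoned, and every amount below is a fraction of the starting material charged.

in all of them: gas phase 8.3 mM (held); catalyst 5.2 mM
- dawn: starting material 0.10 M; run made earlier
- summer: starting material 0.42 M; run made earlier
- flask: starting material 0.21 M; time 15 d

- dawn (time / d: target / %): 1.25: 45.9; 1.67: 54.2; 2.50: 65.8; 3.00: 69.5; 5.00: 72.7; 6.00: 71.3; 10.0: 64.7
- summer (time / d: target / %): 1.25: 37.3; 1.67: 46.8; 2.50: 59.4; 3.00: 64.6; 5.00: 71.3; 6.00: 71.5; 10.0: 64.9

(each reading ± 0.3 percentage points)

- time, not beyond 15 d, at which the flask holds most target
- the amount of target, in percent of the starting material charged, at that time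
- the first time at which target reaches 36%, in the same percent, in d

- at the start none of the gas phase is in solution

Take first the main step by itself, starting material to target: its curve climbs and stays up, yet the dawn run falls from 71.3% at 6.00 d to 64.7% at 10.0 d. So a first-order loss of target is added, and those two readings give 0.0243 d⁻¹, the fade constant: the fraction of target lost per day past the peak. Putting the fade back into the last dawn reading gives a working ceiling of 82.5%, which is a back-extrapolation of that reading, used here as a fitting number for the height of the curve and not as the yield of the main step.

Going round once more, the reading at 3.00 d, with its fade undone and held against that ceiling, gives a pseudo-first-order uptake constant of 0.789 d⁻¹ for dawn. The same reckoning gives 0.616 d⁻¹ for summer, slower at the heavier charge. The last addition is this load: the flask's charge lies near the geometric middle of the two charges, so its uptake is taken as their geometric mean, 0.697 d⁻¹. With these two steps, target in the flask tops at ln(uptake/fade)/(uptake − fade), which is 4.99 d, at the ceiling times exp(−fade × time), which is 73.1%.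

The forecast gives 4.8 d, 72.6% and 0.97 d, adding that the “target only declines afterwards”. Its peak time is earlier than the one reckoned here, and the early level is left to it.

The flask peaks at 4.76 d with 72.7% of target and reaches the asked level at 0.989 d. At that peak it also holds 19.5% of isomer of the product.

    gas phase ⇌ dissolved gas, rate k1*(csat - [dissolved gas]) (kL = 0.0388 min⁻¹)
    starting material + dissolved gas + catalyst → catalyst + target (k = 9.50 M⁻² min⁻¹)
    target ⇌ isomer of the product (K = 0.756, k = 6.66 × 10⁻⁵ min⁻¹)

Carried from the peak by the fade constant, target at 9.52 d comes to 64.8%, and the flask holds 65.2%. For a second flask of the same charge, read at 10 d, the fade constant gives 64.0%, and that flask holds 64.5%.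

Readings and results were generated by integration with made-up constants; scatter was added.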